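**Assumption:** the target has no stereocentre, and its one biaryl axis carries only two ortho substituents (CH2 and OH), so it is not configurationally stable. The target is therefore achiral, "single enantiomer" does not apply, and no stereocontrol is needed.

## Retrosynthetic overview

1. Giganteone A (13) ⇒ global O-debenzylation of the di-O-benzyl dimer 12.
2. Key step: 12 ⇒ the biaryl bond is made by a biomimetic dehydrogenative hetero-dimerisation, malabaricone C o-quinone (11, electrophile) + catechol-benzylated malabaricone C (9, nucleophile). No halide or boron handles are used, and both partners come from the single intermediate 9.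
3. 9 ⇒ sp3–sp2 B-alkyl Suzuki coupling of keto-olefin 5 with aryl bromide 7; 5 ⇒ C2-lithiated resorcinol bis-MOM ether + Weinreb amide of non-8-enoic acid.
4. Rings: none is constructed. The four benzene rings are bought (2 × resorcinol, 2 × 4-bromocatechol). Order of assembly: resorcinol ring acylated, catechol ring attached, biaryl bond last.
5. Deliberately avoided first choice: Suzuki–Miyaura biaryl coupling of two separately halogenated/borylated, fully protected halves.

## Route

**Step 1**
Reactants: 1 resorcinol
Product: 2 1,3-bis(methoxymethoxy)benzene
Conditions: MOMCl (2.5 equiv), i-Pr2NEt, CH2Cl2, 0 °C → rt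
Reagents that add atoms: chloromethyl methyl ether, COCCl
Why: Williamson-type O-alkylation of both phenols; MOM is the directing group for step 3 and is later removed by acid without touching benzyl ethers.

**Step 2**
Reactants: 3 non-8-enoic acid
Product: 4 N-methoxy-N-methylnon-8-enamide
Conditions: CDI, CH2Cl2, rt; then MeNH(OMe)·HCl, rt
Reagents that add atoms: N,O-dimethylhydroxylamine hydrochloride, CNOC.Cl
Why: Weinreb amide formation via the acyl imidazolide; the terminal alkene is inert.

**Step 3**
Reactants: 2 1,3-bis(methoxymethoxy)benzene; 4 N-methoxy-N-methylnon-8-enamide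
Product: 5 1-[2,6-bis(methoxymethoxy)phenyl]non-8-en-1-one
Conditions: 2 (1.3 equiv), n-BuLi, THF, 0 °C → rt, 1 h; then 4, −78 → 0 °C; aq. NH4Cl
Reagents that add atoms: none
Why: Directed ortho-metalation at C2 (between the two OMOM groups) followed by Weinreb ketone synthesis; the chelated tetrahedral intermediate prevents over-addition and fixes the 2,6-dioxygenated acyl pattern that Friedel–Crafts acylation cannot give.

**Step 4**
Reactants: 6 4-bromocatechol
Product: 7 1,2-bis(benzyloxy)-4-bromobenzene
Conditions: BnBr (2.3 equiv), K2CO3, DMF, rt
Reagents that add atoms: benzyl bromide, BrCc1ccccc1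
Why: Williamson etherification; benzyl survives the acid in step 6 and is removed by neutral hydrogenolysis later.

**Step 5**
Reactants: 5 1-[2,6-bis(methoxymethoxy)phenyl]non-8-en-1-one; 7 1,2-bis(benzyloxy)-4-bromobenzene
Product: 8 9-[3,4-bis(benzyloxy)phenyl]-1-[2,6-bis(methoxymethoxy)phenyl]nonan-1-one
Conditions: 5, 9-BBN dimer (1.1 equiv B–H), THF, 0 °C → rt, 3 h; then 7, Pd(dppf)Cl2 (5 mol %), 3 M aq. K3PO4, THF/DMF, 60 °C
Reagents that add atoms: none (9-BBN delivers only H; boron is lost)
Why: Anti-Markovnikov hydroboration of the terminal alkene, which outpaces reduction of the di-ortho-substituted, twisted aryl ketone, then B-alkyl Suzuki–Miyaura coupling gives the saturated (CH2)8 tether with Bn and MOM intact.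

**Step 6**
Reactants: 8
Product: 9 9-[3,4-bis(benzyloxy)phenyl]-1-(2,6-dihydroxyphenyl)nonan-1-one (3′,4′-di-O-benzylmalabaricone C)
Conditions: 3 M HCl, MeOH/THF, 50 °C
Reagents that add atoms: none
Why: Acid-catalysed acetal (MOM) cleavage, assisted by the ortho carbonyl; benzyl ethers and the ketone are stable.

**Step 7** (run on about one fifth of 9)
Reactants: 9
Product: 10 malabaricone C, 9-(3,4-dihydroxyphenyl)-1-(2,6-dihydroxyphenyl)nonan-1-one
Conditions: H2 (1 atm), 10 % Pd/C, EtOAc/MeOH, rt
Reagents that add atoms: none
Why: Hydrogenolysis of the benzyl ethers; the strongly H-bonded, electron-rich 2,6-dihydroxyaryl ketone is not reduced under neutral 1 atm conditions.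

**Step 8** (product used at once as a cold solution, not isolated)
Reactants: 10 malabaricone C
Product: 11 malabaricone C o-quinone, 4-[9-(2,6-dihydroxyphenyl)-9-oxononyl]cyclohexa-3,5-diene-1,2-dione
Conditions: Ag2O (3 equiv), Na2SO4, Et2O/THF, −20 °C, 15 min, dark; cold filtration through Celite under Ar
Reagents that add atoms: none
Why: Two-electron catechol → o-quinone oxidation (Willstätter conditions); the acylresorcinol has no ortho/para dihydroxy relationship and is not oxidised, and filtration removes all oxidant before the coupling.

**Step 9** (key step)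
Reactants: 11 malabaricone C o-quinone (1 equiv, added by syringe pump); 9 3′,4′-di-O-benzylmalabaricone C (4 equiv, excess recovered)
Product: 12 3′,4′-di-O-benzylgiganteone A (free catechol on the biaryl ring; benzylated catechol on the other chain terminus)
Conditions: 9, (PhO)2P(O)OH (10 mol %), CH2Cl2/HFIP 4:1, −20 → 0 °C, slow addition of 11; then aq. Na2S2O4
Reagents that add atoms: none
Why: Proposed new method: the acid/HFIP-activated o-quinone is attacked at its unsubstituted β-carbon (ortho to the alkyl chain, the usual site for C-nucleophiles on 4-alkyl-o-quinones) by the only activated carbon of 9 (C3≡C5 of the 2-acylresorcinol, ortho/para to both OH), and tautomerisation restores the catechol; 9 cannot be oxidised or homo-couple because its catechol is benzylated, and inverse slow addition into excess 9 suppresses self-condensation of 11 and redox exchange with the product; closest known reaction types are the conjugate addition of resorcinol/phloroglucinol rings to catechol o-quinones (dehydrodicatechin-type biaryl formation) and Brønsted-acid-catalysed arylation of quinones by phenols/naphthols.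

**Step 10**
Reactants: 12
Product: 13 giganteone A
Conditions: H2 (1 atm), 10 % Pd/C, EtOAc/MeOH, rt; filter under Ar
Reagents that add atoms: none
Why: Neutral hydrogenolysis of the two remaining benzyl ethers; the aryl ketones, the biaryl and the free catechol are untouched, and there is no stereochemistry to scramble.

## Compound list

1 | resorcinol | Oc1cccc(O)c1 | starting material
2 | 1,3-bis(methoxymethoxy)benzene | COCOc1cccc(OCOC)c1 | intermediate
3 | non-8-enoic acid | C=CCCCCCCC(=O)O | starting material
4 | N-methoxy-N-methylnon-8-enamide | C=CCCCCCCC(=O)N(C)OC | intermediate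
5 | 1-[2,6-bis(methoxymethoxy)phenyl]non-8-en-1-one | C=CCCCCCCC(=O)c1c(OCOC)cccc1OCOC | intermediate
6 | 4-bromocatechol (4-bromobenzene-1,2-diol) | Oc1ccc(Br)cc1O | starting material
7 | 1,2-bis(benzyloxy)-4-bromobenzene | Brc1ccc(OCc2ccccc2)c(OCc2ccccc2)c1 | intermediate
8 | 9-[3,4-bis(benzyloxy)phenyl]-1-[2,6-bis(methoxymethoxy)phenyl]nonan-1-one | COCOc1cccc(OCOC)c1C(=O)CCCCCCCCc1ccc(OCc2ccccc2)c(OCc2ccccc2)c1 | intermediate
9 | 9-[3,4-bis(benzyloxy)phenyl]-1-(2,6-dihydroxyphenyl)nonan-1-one | O=C(CCCCCCCCc1ccc(OCc2ccccc2)c(OCc2ccccc2)c1)c1c(O)cccc1O | intermediate (nucleophilic partner)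
10 | malabaricone C | O=C(CCCCCCCCc1ccc(O)c(O)c1)c1c(O)cccc1O | intermediate
11 | malabaricone C o-quinone | O=C(CCCCCCCCC1=CC(=O)C(=O)C=C1)c1c(O)cccc1O | intermediate (not isolated; electrophilic partner)
12 | 3′,4′-di-O-benzylgiganteone A | O=C(CCCCCCCCc1cc(O)c(O)cc1-c1ccc(O)c(C(=O)CCCCCCCCc2ccc(OCc3ccccc3)c(OCc3ccccc3)c2)c1O)c1c(O)cccc1O | intermediate
13 | giganteone A | O=C(CCCCCCCCc1cc(O)c(O)cc1-c1ccc(O)c(C(=O)CCCCCCCCc2ccc(O)c(O)c2)c1O)c1c(O)cccc1O | target

## Summary

**Total step count:** 10 (steps 8 and 9 are telescoped, so 9 isolations).

**Longest linear sequence:** 8 steps (3 → 4 → 5 → 8 → 9 → 10 → 11 → 12 → 13).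

**Three steps most likely to fail, with fallbacks:**

1. **Step 9, o-quinone arylation.** Risks are low nucleophilicity of the acylresorcinol, over-arylation, and redox exchange of 12 with 11 followed by dibenzofuran closure. Fallback: revert to a polarity-defined cross-coupling. Brominate 9 at resorcinol C3 (NBS) and protect it. Brominate 8 on the catechol ring ortho to the chain (para to OBn) and convert it to the pinacol boronate (Miyaura borylation). Join the two by Suzuki–Miyaura coupling, then deprotect globally.
2. **Step 8, generation and lifetime of the 4-alkyl-o-quinone.** Risks are tautomerisation to the p-quinone methide, self-condensation through its own resorcinol, and loss on silver. Fallback: avoid a discrete quinone altogether. Either run an anodic dehydrogenative phenol–arene cross-coupling of 10 with excess 9 (BDD anode, HFIP), or generate the quinone enzymatically (tyrosinase or laccase/O2, pH 6 buffer/acetone) in the presence of 9 so that it is trapped as it forms.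
3. **Step 5, hydroboration/B-alkyl Suzuki with a ketone present.** Risks are competing ketone reduction by 9-BBN and sluggish coupling of the electron-rich bromide. Fallback: change the bond-forming order. Couple 7 with the 9-BBN adduct of methyl non-8-enoate (the ester is inert to 9-BBN), convert the resulting ester to the Weinreb amide, and add lithiated 2 as the last C–C bond of the monomer.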